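Labdane numbering (C1–C20) is used for every intermediate. TBS = tert-butyldimethylsilyl, TES = triethylsilyl, TMS = trimethylsilyl, DET = diethyl tartrate.

## Analysis of the target

The target is an unsymmetrical dimer of two 2,3-seco-8,13-epoxylabdanes, in each of which a cyclohexane ring B (C5–C10) is trans-fused along C8–C9 to a tetrahydropyran (O, C8, C9, C11, C12, C13). Ring A is absent, cut between C2 and C3, so that C10 carries CH2CO2H (C1, C2) and C5 carries C(CH3)2CO2H (C4, C3); the halves are joined by an ester between the hindered C3 carboxyl of the "vinyl half" (C13 bears C14=C15) and the primary C15 hydroxyl of the "diol half", whose secondary C14 hydroxyl stays free. Ring B has the same configuration in both halves (5S,8S,9S,10R): H5 and H9 are cis to each other and trans to the C10 methyl, the C8 methyl (C17) is axial and syn to the C10 methyl, and the C8 oxygen is equatorial, syn to H9 and anti to C11. The halves differ at C13, which is S in the vinyl half (C16 axial, cis to C17) and R in the diol half (C14 axial), where C14 is R. Sensitive groups are the tertiary allylic ether (acid), the β-hydroxy ester junction (base, acyl migration), three free acids, and the vinyl group, which forbids late hydrogenation. The synthesis is hard because ring B has four contiguous stereocentres, two of them fully substituted (C8, C10) and flanked by the quaternary C4, because the ester must be formed at the more hindered of two carboxyls, and because the two halves need opposite configurations at C13. The strategy rests on one feature: C8 carries a methyl group and the ring oxygen and lies 1,4 to C5 across ring B, while C9 and C10 carry C11 and C1. Ring B is therefore what is left of a 2-methylfuran (C5 to C8, oxygen on C8) after [4+2] addition to a C9=C10 alkene and scission of the C5–O bond.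

## Retrosynthetic reasoning

**Unmasking (45 from 44).** The three acids are released last from allyl esters. These come off under neutral conditions that spare the junction ester, the free C14 hydroxyl and the vinyl group.

**Junction ester (44 to 37 and 43).** The ester is cut at the C15–O bond, not at the acyl–oxygen bond. The C3 carboxyl sits on a quaternary carbon next to a ring carbon, so acyl transfer from it would be slow and would need C14 protection. As a carboxylate it is a normal nucleophile. The forward reaction is attack of the carboxylate of 37 on the terminal epoxide 43 at C15, which also delivers the free C14 hydroxyl. Acid 37 needs only C2 masked, which selective esterification of the diacid 36 at its unhindered carboxyl provides.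

**Pyran, O–C13 (35 and 43 back to 32 and 38, both from 31).** The two halves need opposite configurations at C13. Cutting O–C13 leads to two epoxy alcohols, 32 and 38, that differ only in the configuration of the epoxide and are made from one E allylic alcohol 31 by the two enantiomeric epoxidation catalysts. The C8 hydroxyl opens each at C13 with inversion (33, 39). In the vinyl series the resulting diol 33 is deoxygenated through 34 to the vinyl group of 35. In the diol series the C14 carbinol of 39 has the wrong configuration, and this is corrected when the terminal epoxide 43 is closed on C14 from the C15 oxygen (41 to 43).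

**Ring A, C2–C3 (31 back to 30, 28, 26).** The C2 and C3 carboxyls are the two ends of a cyclohexanone. The C3 ketone of 28 can enolise only towards C2 because C4 is quaternary, so formylation and oxidative cleavage (29 to 30) are regiospecific. The cut is placed after the C7 oxygen is gone and after the side-chain ester has been reduced, since a second enolisable ketone or an ester reduction in the presence of the ring A esters would both interfere.

**Side chain and ring B adjustment (26 back to 23, 21, 18).** C12–C15 are attached by two olefinations, C11=C12 with 19 and C13=C14 with 8. One hydrogenation (20 to 21) saturates C11–C12 and sets H5. The C7 carbonyl, needed only to open the bridge, is removed through 24 and 25. The neighbouring C8 hydroxyl of 23 is what distinguishes C7 from the C3 ketone.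

**C5–O bond (18 back to 17).** Ring B of 18 is the opened form of the oxygen-bridged bicycle 17. The forward step must break C5–O and keep C8–O. The enol ether at C7 in 17 is conjugated with C5 only, which makes the scission regiospecific.

**Key disconnection, C5–C10 and C8–C9 (17 back to 16).** Both bonds of ring B that join the former furan carbons to C9 and C10 are cut, together with the temporary ring A bond C5–C10. This removes two rings and four stereocentres at once and leads to the achiral chain 16. In the forward direction the tether forces C1 syn to the oxygen bridge, and the E alkene then places C11 anti. This is the relationship of the C8 oxygen, H9, C1 and C11 in the target. Only the absolute sense is left to a chiral Lewis acid.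

**Siloxyfuran (16 back to 15, 14, 13, 12, 11).** The enal and ketone of 16 come from diol 15 and ester 14. The 3-siloxyfuran of 14 is the silylated enol of furanone 13, and 13 is the cyclised form of hydroxy ynone 12, which is released from its acetate 11. Ynone 11 is cut at the alkyne–acyl bond into alkyne 9 and acid chloride 10.

**Chain (9 back to 7 and 8; 7 back to 2 and 3; 2 from 1).** The E trisubstituted alkene is an olefination of the methyl ketone of 7 with 8. Ketone 7 is an acylation of the Grignard reagent 4 (from 3) by amide 2, itself made from acid 1. All chain-building olefin chemistry is finished before the acid-sensitive siloxyfuran is formed.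

## Alternatives that were turned down

**Alternative 1: epoxide relay into the pyran.**
- Disconnection: the O–C13 bond of the protected diol half A1, the bis(2-trimethylsilylethyl) ester that carries the free 14,15-diol, leading back to the (13S,14R)-13,14-epoxy-8,15-diol bis(2-trimethylsilylethyl) ester A2.
- Forward key step: Ti(OiPr)4 or camphorsulfonic acid lets the tertiary C8 hydroxyl open A2 at C13 with inversion, which closes the pyran and gives A1.
- For it: C13 and C14 are both set by a Sharpless epoxidation under reagent control. The closure is 6-exo at the carbon best able to carry positive charge. The product A1 already has the diol needed for the junction.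
- Against it: it is a closing move. A2 must already contain ring B with C5, C8, C9 and C10, the quaternary C4 and C10, and the tertiary C8 alcohol, so it is as hard as a half of the target. The (13S,14R) epoxide belongs to the Z (nerol-type) allylic alcohol, the harder trisubstituted geometry to make. The vinyl half needs the C13-epimeric series and a deoxygenation. A tertiary alcohol must displace at a tertiary carbon.
- Comparison: on C13 and C14 the route through A2 and A1 is stronger than anything a cycloaddition can offer. The chosen route therefore uses the same kind of closure as a tactic (steps 22 and 28), from the E series and at the price of an inversion at C14. What the chosen strategy offers in its place is ring B itself, with four stereocentres, from an achiral chain.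

**Alternative 2: epoxy-polyene tricyclisation.**
- Disconnection: C4–C5, C9–C10 and O–C8 of the tricycle A3, ent-manoyl oxide carrying an equatorial C3 hydroxyl, back to (3R,13S)-epoxygeranyllinalool A4, whose terminal epoxide lies at C3–C4.
- Forward key step: MeAlCl2 opens the epoxide of A4, the two E alkenes close ring A and ring B, and the C13 hydroxyl captures the C8 cation, giving A3.
- For it: three rings, three skeletal bonds and the centres C3, C5, C8, C9 and C10 are formed in one step from an acyclic precursor. Their relative configuration follows from chair–chair folding. C13 is carried in with A4, and the C3 hydroxyl of A3 is the handle for ring A scission. It is clearly the shorter route and is stronger on step economy.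
- Against it: hydroxyl-terminated epoxy-polyene cascades are diverted to partly cyclised and eliminated products. The absolute configuration of the whole ring system hangs on one remote epoxide. Two C13-epimeric precursors are needed for the two halves. C14 of the diol half must later be set on the vinyl group of A3, next to a quaternary carbon, where neither substrate nor reagent control is strong.
- Comparison: the chosen strategy gives up step economy. In return its relative configuration is fixed by the tether and the alkene geometry, not by the folding of a cation. Both C13 epimers and C14 are set late from one common intermediate by reagent control.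

**Alternative 3: three-component allylation and Michael trapping on ring B.**
- Disconnection: C10–C1 and C9–C11 of the ring B diketone A5, back to the 4-substituted 3-methylcyclohexenone A6, allyltrimethylsilane A7 and methyl vinyl ketone A8.
- Forward key step: TiCl4 promotes conjugate addition of A7 to C10 of A6, and the titanium enolate is trapped with A8, giving A5 with its C10 allyl and C9 oxobutyl groups.
- For it: no temporary ring. The allyl group is a direct precursor of the C2 carboxyl and the ester of A6 is already C3. The C5 substituent should direct the allyl group anti and the C9 chain trans to it. The approach is convergent, and A7 and A8 are simple reagents.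
- Against it: the conjugate addition must create the quaternary C10 next to the bulky C5 substituent. A5 is a 1,5-diketone and is set up for Robinson-type aldol closure. C8 remains a ketone, and methyl addition from the face needed for the axial C17 methyl is the face blocked by the axial C10 methyl, so the intrinsic preference gives the wrong C8 epimer. A6 must be made as a single enantiomer.
- Comparison: it is stronger in avoiding the sacrificial ring A and the later removal of an oxygen at C7. The chosen strategy fixes the C8 methyl and oxygen, together with C9 and C10, in the ring-forming step, because they are already the 2-methyl and ring oxygen of the furan.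

Key step: step 9

## Route

Assumption: the sense of induction in step 9 is assigned by analogy with the accepted formyl C–H···O binding model for enals, so the (S)-diphenylprolinol-derived catalyst is written; if the sense is the opposite, its enantiomer is used and nothing else changes.

Step 1
Reactants: 1 2,2-dimethylbut-3-ynoic acid
Product: 2 N-methoxy-N,2,2-trimethylbut-3-ynamide
Conditions: CDI, CH2Cl2, rt; then MeNHOMe·HCl, rt
Reagents that add atoms: N,O-dimethylhydroxylamine hydrochloride, CNOC.Cl
Why: Weinreb amide formation through the acyl imidazole; the quaternary α-carbon excludes ketene formation and the terminal alkyne is inert.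

Step 2
Reactants: 2 N-methoxy-N,2,2-trimethylbut-3-ynamide; 3 2-(2-bromoethyl)-2-methyl-1,3-dioxolane
Product: 7 3,3-dimethyloct-1-yne-4,7-dione, via Grignard reagent 4 (not isolated), via magnesium acetylide 5 (not isolated), via dioxolane ketone 6 (not isolated)
Conditions: 3, Mg, THF, 25 °C; 2, EtMgBr (1.0 equiv), THF, 0 °C; then 4 (1.3 equiv), 0 °C → rt; then 2 M HCl, rt
Reagents that add atoms: water, O
Why: Weinreb ketone synthesis: EtMgBr first turns the alkyne into its magnesium acetylide, which is too hindered and too weak a nucleophile to attack the amide; the primary Grignard reagent then adds once to give the stable chelate, and the acidic quench releases the ketone and hydrolyses the dioxolane in the same flask.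

Step 3
Reactants: 7 3,3-dimethyloct-1-yne-4,7-dione; 8 triethyl phosphonoacetate
Product: 9 ethyl (2E)-3,7,7-trimethyl-6-oxonon-2-en-8-ynoate
Conditions: NaH, THF, 0 °C → rt; chromatography
Reagents that add atoms: none
Why: Horner–Wadsworth–Emmons olefination: only the methyl ketone reacts, since the other carbonyl is flanked by a quaternary carbon and the phosphonate anion is too weak a base to deprotonate the alkyne or start aldol closure of the 1,4-diketone; the E isomer should predominate and the Z isomer is removed here.

Step 4
Reactants: 9 ethyl (2E)-3,7,7-trimethyl-6-oxonon-2-en-8-ynoate; 10 (S)-2-acetoxypropanoyl chloride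
Product: 11 ethyl (2E,11S)-11-acetoxy-3,7,7-trimethyl-6,10-dioxododec-2-en-8-ynoate
Conditions: PdCl2(PPh3)2 (2 mol%), CuI (4 mol%), Et3N, THF, rt
Reagents that add atoms: none
Why: Acyl Sonogashira coupling (copper acetylide, oxidative addition of the acid chloride to zerovalent palladium, reductive elimination) gives the ynone without a strong base, which the enolisable ketone would not tolerate; the lactate-derived stereocentre disappears in step 6, so its integrity does not matter.

Step 5
Reactants: 11 ethyl (2E,11S)-11-acetoxy-3,7,7-trimethyl-6,10-dioxododec-2-en-8-ynoate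
Product: 13 ethyl (2E)-3,7-dimethyl-7-(5-methyl-4-oxo-4,5-dihydrofuran-2-yl)-6-oxooct-2-enoate, via hydroxy ynone 12 (not isolated)
Conditions: K2CO3, EtOH, 0 °C → rt
Reagents that add atoms: none
Why: Ethanolysis of the acetate followed by base-mediated 5-endo-dig oxa-Michael cyclisation of the α'-hydroxy ynone, a known route to furan-3(2H)-ones; ethanol makes ester exchange at the enoate degenerate, and ethoxide adding first to the ynone converges on the same furanone by addition–elimination.

Step 6
Reactants: 13 ethyl (2E)-3,7-dimethyl-7-(5-methyl-4-oxo-4,5-dihydrofuran-2-yl)-6-oxooct-2-enoate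
Product: 14 ethyl (2E)-7-[4-(tert-butyldimethylsilyloxy)-5-methylfuran-2-yl]-3,7-dimethyl-6-oxooct-2-enoate
Conditions: TBSOTf (1.05 equiv), Et3N, CH2Cl2, −78 → 0 °C
Reagents that add atoms: tert-butyldimethylsilyl trifluoromethanesulfonate, CC(C)(C)[Si](C)(C)OS(=O)(=O)C(F)(F)F
Why: Soft enolisation and O-silylation: the furanone is by far the most readily enolised carbonyl because its enol is an aromatic 3-hydroxyfuran; the hindered ketone and the enoate are not silylated with one equivalent at low temperature.

Step 7
Reactants: 14 ethyl (2E)-7-[4-(tert-butyldimethylsilyloxy)-5-methylfuran-2-yl]-3,7-dimethyl-6-oxooct-2-enoate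
Product: 15 (2E)-7-[4-(tert-butyldimethylsilyloxy)-5-methylfuran-2-yl]-3,7-dimethyloct-2-ene-1,6-diol
Conditions: i-Bu2AlH (4 equiv), CH2Cl2, −78 °C; aq. potassium sodium tartrate
Reagents that add atoms: none
Why: Hydride reduction: i-Bu2AlH gives 1,2-reduction of the enoate to the E allylic alcohol and necessarily also reduces the ketone; the carbinol configuration is immaterial because both alcohols are reoxidised, and the siloxyfuran is inert to hydride.

Step 8
Reactants: 15 (2E)-7-[4-(tert-butyldimethylsilyloxy)-5-methylfuran-2-yl]-3,7-dimethyloct-2-ene-1,6-diol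
Product: 16 (2E)-7-[4-(tert-butyldimethylsilyloxy)-5-methylfuran-2-yl]-3,7-dimethyl-6-oxooct-2-enal
Conditions: (n-Pr4N)[RuO4] (5 mol%), NMO, 4 Å MS, CH2Cl2, rt
Reagents that add atoms: none
Why: Ley–Griffith oxidation takes the allylic alcohol to the E enal and the secondary alcohol back to the ketone under neutral conditions that spare the acid- and oxidant-sensitive siloxyfuran and do not isomerise the alkene.

Step 9
Reactants: 16 (2E)-7-[4-(tert-butyldimethylsilyloxy)-5-methylfuran-2-yl]-3,7-dimethyl-6-oxooct-2-enal
Product: 17 oxygen-bridged adduct: 5,8-epoxy bridge, C6=C7 silyl enol ether (7-OTBS), 3-ketone in ring A, 11-al; bridge oxygen syn to C1 and H9, anti to C11 and the C10 methyl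
Conditions: (S)-B-(o-tolyl)-α,α-diphenylprolinol oxazaborolidine (20 mol%), Tf2NH (18 mol%), CH2Cl2, −78 → −40 °C; Et3N quench at −78 °C
Reagents that add atoms: none
Why: Proposed new method: the oxazaborolidinium ion binds the formyl oxygen of the E enal and lowers its LUMO, and the 3-siloxyfuran (C5 to C8) adds across C9=C10 in a concerted, asynchronous [4+2] that forms C5–C10 and C8–C9 and turns the furan oxygen into the C5–O–C8 bridge; the closest known reaction type is the Lewis acid-promoted intramolecular Diels–Alder reaction of furans with tethered enones and enals, and the new element is its combination with a chiral oxazaborolidinium catalyst, known for intermolecular furan and intramolecular triene cycloadditions. Ring A closes in the type 1 intramolecular mode (6-exo-trig at C10 through the tether C4, C3, C2, C1) and ring B (C5 to C10) is closed by the cycloaddition itself. The four-atom tether can only span the face of the furan that becomes the bridge side, so C1 ends syn (exo) to oxygen; because the alkene is E, C11 and the C10 methyl are then anti, which fixes C5, C8, C9 and C10 relative to one another. The absolute sense (bonding to the Re face of C9) is the only element left to the catalyst, whose aryl group is meant to cover the opposite face. The step needs periselectivity over Mukaiyama–Michael addition, and this is secured because the nucleophilic furan carbon C8 cannot reach the β-carbon C10 through this tether and the intermolecular version would have to join two fully substituted carbons. It also needs kinetic trapping of a reversible adduct, hence low temperature, an amine quench and immediate use in step 10. The gem-dimethyl group at C4 and the sp2 carbon C3 favour the folded conformer.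

Step 10
Reactants: 17 oxygen-bridged adduct
Product: 18 8-(tert-butyldimethylsilyloxy)-3,7-dioxo-5-en-11-al: ring A 3-ketone, ring B 5-en-7-one, 8-OTBS syn to H9, 9-CHO trans to the C8 oxygen
Conditions: TBSOTf (0.2 equiv), 2,6-di-tert-butyl-4-methylpyridine (0.3 equiv), CH2Cl2, −78 → −20 °C
Reagents that add atoms: none
Why: Lewis acid-induced opening of an oxanorbornenyl silyl enol ether, the reaction by which 7-oxanorbornan-2-ones are converted into 4-siloxycyclohex-2-enones with silyl triflates: the bridge oxygen is silylated, only the C5–O bond is in vinylogous conjugation with the enol ether oxygen and ionises, and triflate removes the silyl group from O7 to regenerate the catalyst; base is avoided because with a free aldehyde it would open the other C–O bond through the C9 enolate and expose a β-alkoxy aldehyde to retro-aldol cleavage, whereas here O8 ends up silylated.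

Step 11
Reactants: 18 8-(tert-butyldimethylsilyloxy)-3,7-dioxo-5-en-11-al; 19 dimethyl (2-oxopropyl)phosphonate
Product: 20 (11E)-8-(tert-butyldimethylsilyloxy)-14,15-dinorlabda-5,11-diene-3,7,13-trione
Conditions: LiCl, i-Pr2NEt, MeCN, rt
Reagents that add atoms: none
Why: Horner–Wadsworth–Emmons reaction under Masamune–Roush conditions: the lithium-chelated keto phosphonate is deprotonated by a tertiary amine that is too weak to enolise the hindered aldehyde or to eliminate the β-siloxy group; the E enone results.

Step 12
Reactants: 20 (11E)-8-(tert-butyldimethylsilyloxy)-14,15-dinorlabda-5,11-diene-3,7,13-trione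
Product: 21 8-(tert-butyldimethylsilyloxy)-14,15-dinorlabdane-3,7,13-trione with H5 cis to H9 and trans to the C10 methyl
Conditions: H2 (4 bar), 10% Pd/C, EtOAc, rt
Reagents that add atoms: none
Why: Heterogeneous hydrogenation: the side-chain alkene is reduced readily, and the ring enone takes hydrogen from the face opposite to the axial methyl groups on C10 and C8, which puts H5 cis to H9 and trans to the C10 methyl (trans fusion, as in the hydrogenation of steroidal 5-en-7-ones); ketones and the silyl ether are untouched.

Step 13
Reactants: 21 8-(tert-butyldimethylsilyloxy)-14,15-dinorlabdane-3,7,13-trione; 8 triethyl phosphonoacetate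
Product: 22 ethyl (13E)-8-(tert-butyldimethylsilyloxy)-3,7-dioxolabd-13-en-15-oate
Conditions: NaH, THF, 0 °C → rt; chromatography
Reagents that add atoms: none
Why: Horner–Wadsworth–Emmons olefination of the only unhindered carbonyl (C3 and C7 are each flanked by a quaternary carbon); O8 is still silylated, so neither α-ketol rearrangement nor conjugate addition of an alkoxide to the new enoate can occur under base; the E isomer is expected to predominate and the Z isomer is removed here.

Step 14
Reactants: 22 ethyl (13E)-8-(tert-butyldimethylsilyloxy)-3,7-dioxolabd-13-en-15-oate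
Product: 23 ethyl (13E)-8-hydroxy-3,7-dioxolabd-13-en-15-oate
Conditions: 48% aq. HF, MeCN, rt
Reagents that add atoms: none
Why: Fluoride cleavage of the tertiary silyl ether under acidic conditions, which avoids base-induced α-ketol rearrangement; the enoate and both ketones are stable.

Step 15
Reactants: 23 ethyl (13E)-8-hydroxy-3,7-dioxolabd-13-en-15-oate
Product: 24 ethyl (13E)-7,8-dihydroxy-3-oxolabd-13-en-15-oate (7-OH trans to 8-OH)
Conditions: Me4NBH(OAc)3, MeCN–AcOH (1:1), −20 °C → rt
Reagents that add atoms: none
Why: Hydroxyl-directed reduction (Saksena–Evans type): exchange with the C8 hydroxyl gives an alkoxyborohydride that delivers hydride to the adjacent C7 carbonyl only; the isolated C3 ketone and the enoate are not reduced by triacetoxyborohydride, and the C7 configuration (expected trans to O8) is immaterial.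

Step 16
Reactants: 24 ethyl (13E)-7,8-dihydroxy-3-oxolabd-13-en-15-oate
Product: 25 ethyl (13E)-8-hydroxy-3-oxo-7-(phenoxythiocarbonyloxy)labd-13-en-15-oate
Conditions: PhOC(S)Cl, pyridine, DMAP (cat.), CH2Cl2, 0 °C → rt
Reagents that add atoms: O-phenyl chlorothionoformate, S=C(Cl)Oc1ccccc1
Why: Thioacylation of the secondary alcohol; the tertiary C8 hydroxyl is not acylated under these conditions, and the product is reduced without delay so that cyclisation onto O8 cannot compete.

Step 17
Reactants: 25 ethyl (13E)-8-hydroxy-3-oxo-7-(phenoxythiocarbonyloxy)labd-13-en-15-oate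
Product: 26 ethyl (13E)-8-hydroxy-3-oxolabd-13-en-15-oate
Conditions: Bu3SnH, AIBN (cat.), toluene, 90 °C
Reagents that add atoms: none
Why: Barton–McCombie deoxygenation: the stannyl radical adds to C=S, the C7–O bond fragments and the secondary radical abstracts hydrogen; the side chain is equatorial on C9 and out of reach of the C7 radical, and ketone, enoate and tertiary alcohol are inert.

Step 18
Reactants: 26 ethyl (13E)-8-hydroxy-3-oxolabd-13-en-15-oate
Product: 28 (13E)-8,15-dihydroxylabd-13-en-3-one, via bis-TMS enol ether 27 (not isolated)
Conditions: TMSOTf, Et3N, CH2Cl2, −20 °C; then i-Bu2AlH, CH2Cl2, −78 °C; then 1 M HCl, THF, 0 °C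
Reagents that add atoms: none
Why: In situ protection: the ketone enolises only towards C2 and is masked as its silyl enol ether (O8 is silylated at the same time), so i-Bu2AlH reduces only the enoate to the E allylic alcohol; aqueous acid then returns the ketone and the tertiary alcohol.

Step 19
Reactants: 28 (13E)-8,15-dihydroxylabd-13-en-3-one
Product: 30 (13E)-8,15-dihydroxy-2,3-secolabd-13-ene-2,3-dioic acid, via hydroxymethylene ketone 29 (not isolated)
Conditions: NaH, HCO2Et, THF, 0 °C → rt; then 30% H2O2, 2 M NaOH, MeOH, 0 °C → rt; HCl to pH 2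
Reagents that add atoms: hydrogen peroxide, OO; water (aqueous sodium hydroxide), O
Why: Claisen formylation at C2, the only enolisable position, followed by oxidative cleavage of the 2-hydroxymethylene 3-ketone with alkaline hydrogen peroxide, the classical scission of ring A ketones to 2,3-seco diacids; the formyl carbon leaves as formate, any formate ester formed on the allylic alcohol is saponified, and the electron-rich alkene is not attacked by the nucleophilic oxidant.

Step 20
Reactants: 30 (13E)-8,15-dihydroxy-2,3-secolabd-13-ene-2,3-dioic acid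
Product: 31 diallyl (13E)-8,15-dihydroxy-2,3-secolabd-13-ene-2,3-dioate
Conditions: allyl bromide, K2CO3, DMF, rt
Reagents that add atoms: allyl bromide, C=CCBr
Why: SN2 O-alkylation of the two carboxylates; the alcohols are not alkylated under carbonate, and alkylation, unlike acyl activation, is insensitive to the hindrance at C3.

Step 21
Reactants: 31 diallyl (13E)-8,15-dihydroxy-2,3-secolabd-13-ene-2,3-dioate
Product: 32 diallyl (13R,14R)-13,14-epoxy-8,15-dihydroxy-2,3-secolabdane-2,3-dioate
Conditions: Ti(OiPr)4 (10 mol%), D-(−)-DET (12 mol%), t-BuOOH, 4 Å MS, CH2Cl2, −20 °C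
Reagents that add atoms: tert-butyl hydroperoxide, CC(C)(C)OO
Why: Sharpless asymmetric epoxidation under reagent control: by analogy with geraniol the D-(−)-tartrate catalyst gives the (13R,14R)-epoxide of the E allylic alcohol; the remote ring stereocentres, the tertiary alcohol and the allyl esters do not interfere.

Step 22
Reactants: 32 diallyl (13R,14R)-13,14-epoxy-8,15-dihydroxy-2,3-secolabdane-2,3-dioate
Product: 33 diallyl (13S,14R)-8,13-epoxy-14,15-dihydroxy-2,3-secolabdane-2,3-dioate
Conditions: Ti(OiPr)4 (1.5 equiv), CH2Cl2, 0 °C → rt
Reagents that add atoms: none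
Why: Titanium-assisted intramolecular opening of a 2,3-epoxy alcohol at its C3 position (here C13): chelation through the C15 oxygen activates the epoxide and the C8 hydroxyl attacks the tertiary C13 in the 6-exo mode with inversion, which sets C13 as S (C16 axial) and leaves C14 untouched.

Step 23
Reactants: 33 diallyl (13S,14R)-8,13-epoxy-14,15-dihydroxy-2,3-secolabdane-2,3-dioate
Product: 34 14,15-cyclic thionocarbonate of 33
Conditions: 1,1'-thiocarbonyldiimidazole, DMAP (cat.), THF, 60 °C
Reagents that add atoms: 1,1'-thiocarbonyldiimidazole, S=C(n1ccnc1)n1ccnc1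
Why: Cyclic thionocarbonate formation: the primary alcohol is acylated first and the hindered C14 hydroxyl closes the five-membered ring intramolecularly.

Step 24
Reactants: 34 14,15-cyclic thionocarbonate of 33
Product: 35 diallyl (13S)-8,13-epoxy-2,3-secolabd-14-ene-2,3-dioate
Conditions: 1,3-dimethyl-2-phenyl-1,3,2-diazaphospholidine, THF, 40 °C
Reagents that add atoms: none
Why: Corey–Winter olefination: the phosphorus reagent removes sulfur and the resulting carbene-like species loses CO2 to give the vinyl group; C13 is not involved and the allyl esters do not react with the phosphorus reagent.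

Step 25
Reactants: 35 diallyl (13S)-8,13-epoxy-2,3-secolabd-14-ene-2,3-dioate
Product: 36 (13S)-8,13-epoxy-2,3-secolabd-14-ene-2,3-dioic acid
Conditions: Pd(PPh3)4 (5 mol%), morpholine, THF, rt
Reagents that add atoms: none
Why: Tsuji–Trost deallylation: zerovalent palladium ionises both allyl esters and morpholine captures the allyl groups; the tertiary allylic ether is not ionised under these conditions.

Step 26
Reactants: 36 (13S)-8,13-epoxy-2,3-secolabd-14-ene-2,3-dioic acid
Product: 37 (13S)-8,13-epoxy-2,3-secolabd-14-ene-2,3-dioic acid 2-allyl ester (C3 acid free)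
Conditions: allyl alcohol (1.2 equiv), EDC·HCl, DMAP (cat.), CH2Cl2, 0 °C → rt
Reagents that add atoms: allyl alcohol, C=CCO
Why: Steglich esterification is strongly sensitive to hindrance: the CH2CO2H group on C10 is esterified and the α,α-dimethyl acid on C4 is not; if the two acids first form the cyclic anhydride, the alcohol opens it at the unhindered carbonyl with the same outcome.

Step 27
Reactants: 31 diallyl (13E)-8,15-dihydroxy-2,3-secolabd-13-ene-2,3-dioate
Product: 38 diallyl (13S,14S)-13,14-epoxy-8,15-dihydroxy-2,3-secolabdane-2,3-dioate
Conditions: Ti(OiPr)4 (10 mol%), L-(+)-DET (12 mol%), t-BuOOH, 4 Å MS, CH2Cl2, −20 °C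
Reagents that add atoms: tert-butyl hydroperoxide, CC(C)(C)OO
Why: Sharpless asymmetric epoxidation with the enantiomeric tartrate gives the (13S,14S)-epoxide of the same E allylic alcohol under reagent control.

Step 28
Reactants: 38 diallyl (13S,14S)-13,14-epoxy-8,15-dihydroxy-2,3-secolabdane-2,3-dioate
Product: 39 diallyl (13R,14S)-8,13-epoxy-14,15-dihydroxy-2,3-secolabdane-2,3-dioate
Conditions: Ti(OiPr)4 (1.5 equiv), CH2Cl2, 0 °C → rt
Reagents that add atoms: none
Why: As in step 22, 6-exo opening at C13 with inversion gives the (13R) pyran in which C14 is axial; C14 keeps the S configuration of the epoxide, which is the epimer of what the target needs and is corrected in steps 29 and 30.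

Step 29
Reactants: 39 diallyl (13R,14S)-8,13-epoxy-14,15-dihydroxy-2,3-secolabdane-2,3-dioate
Product: 41 15-O-triethylsilyl 14-O-methanesulfonyl derivative of 39, via 15-O-TES ether 40 (not isolated)
Conditions: TESCl, imidazole, CH2Cl2, −20 °C; then MsCl, Et3N, DMAP, 0 °C → rt
Reagents that add atoms: chlorotriethylsilane, CC[Si](Cl)(CC)CC; methanesulfonyl chloride, CS(Cl)(=O)=O
Why: The primary alcohol is silylated selectively, and the hindered secondary alcohol is then converted into its mesylate through the sulfene, which is little affected by hindrance.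

Step 30
Reactants: 41 15-O-triethylsilyl 14-O-methanesulfonyl derivative of 39
Product: 43 diallyl (13R,14R)-8,13:14,15-diepoxy-2,3-secolabdane-2,3-dioate, via hydroxy mesylate 42 (not isolated)
Conditions: TBAF, THF, 0 °C → rt
Reagents that add atoms: none
Why: Fluoride removes the silyl group and the C15 alkoxide displaces the mesylate intramolecularly (3-exo-tet, SN2) with inversion at C14, giving the (14R)-epoxide; C13 is fully substituted, so elimination cannot compete.

Step 31
Reactants: 37 (13S)-8,13-epoxy-2,3-secolabd-14-ene-2,3-dioic acid 2-allyl ester; 43 diallyl (13R,14R)-8,13:14,15-diepoxy-2,3-secolabdane-2,3-dioate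
Product: 44 tris(allyl) ester of the target (C3 carboxyl of the vinyl half esterified with O15 of the diol half, free (14R)-hydroxyl)
Conditions: Cs2CO3 (0.3 equiv), DMF, 70 °C
Reagents that add atoms: none
Why: Base-catalysed addition of a carboxylic acid to a terminal epoxide: the caesium carboxylate attacks the unhindered C15 (C14 is neopentyl), the epoxide oxygen becomes the free (14R)-hydroxyl, and the pivalate-like ester has no tendency to migrate to the hindered secondary alcohol.

Step 32
Reactants: 44 tris(allyl) ester of the target
Product: 45 CNP0107285.2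
Conditions: Pd(PPh3)4 (10 mol%), morpholine, THF, rt; aq. citric acid
Reagents that add atoms: none
Why: Tsuji–Trost deallylation under neutral conditions releases the three acids without touching the junction ester, the secondary alcohol, the tertiary allylic ether or the vinyl group.

## Compound list

1 | 2,2-dimethylbut-3-ynoic acid | C#CC(C)(C)C(=O)O | starting material
2 | N-methoxy-N,2,2-trimethylbut-3-ynamide | C#CC(C)(C)C(=O)N(C)OC | intermediate
3 | 2-(2-bromoethyl)-2-methyl-1,3-dioxolane | CC1(CCBr)OCCO1 | starting material
4 | [2-(2-methyl-1,3-dioxolan-2-yl)ethyl]magnesium bromide | CC1(CC[Mg]Br)OCCO1 | intermediate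
5 | bromomagnesium acetylide of 2 | Br[Mg]C#CC(C)(C)C(=O)N(C)OC | intermediate
6 | 3,3-dimethyl-6-(2-methyl-1,3-dioxolan-2-yl)hex-1-yn-4-one | C#CC(C)(C)C(=O)CCC1(C)OCCO1 | intermediate
7 | 3,3-dimethyloct-1-yne-4,7-dione | C#CC(C)(C)C(=O)CCC(C)=O | intermediate
8 | triethyl phosphonoacetate | CCOC(=O)CP(=O)(OCC)OCC | starting material
9 | ethyl (2E)-3,7,7-trimethyl-6-oxonon-2-en-8-ynoate | C#CC(C)(C)C(=O)CC/C(C)=C/C(=O)OCC | intermediate
10 | (S)-2-acetoxypropanoyl chloride | C[C@H](OC(C)=O)C(Cl)=O | starting material
11 | ethyl (2E,11S)-11-acetoxy-3,7,7-trimethyl-6,10-dioxododec-2-en-8-ynoate | C[C@H](OC(C)=O)C(=O)C#CC(C)(C)C(=O)CC/C(C)=C/C(=O)OCC | intermediate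
12 | ethyl (2E,11S)-11-hydroxy-3,7,7-trimethyl-6,10-dioxododec-2-en-8-ynoate | C[C@H](O)C(=O)C#CC(C)(C)C(=O)CC/C(C)=C/C(=O)OCC | intermediate
13 | ethyl (2E)-3,7-dimethyl-7-(5-methyl-4-oxo-4,5-dihydrofuran-2-yl)-6-oxooct-2-enoate (ring stereocentre labile, not specified) | CC1OC(=CC1=O)C(C)(C)C(=O)CC/C(C)=C/C(=O)OCC | intermediate
14 | ethyl (2E)-7-[4-(tert-butyldimethylsilyloxy)-5-methylfuran-2-yl]-3,7-dimethyl-6-oxooct-2-enoate | Cc1oc(cc1O[Si](C)(C)C(C)(C)C)C(C)(C)C(=O)CC/C(C)=C/C(=O)OCC | intermediate
15 | (2E)-7-[4-(tert-butyldimethylsilyloxy)-5-methylfuran-2-yl]-3,7-dimethyloct-2-ene-1,6-diol (carbinol centre unspecified) | Cc1oc(cc1O[Si](C)(C)C(C)(C)C)C(C)(C)C(O)CC/C(C)=C/CO | intermediate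
16 | (2E)-7-[4-(tert-butyldimethylsilyloxy)-5-methylfuran-2-yl]-3,7-dimethyl-6-oxooct-2-enal | Cc1oc(cc1O[Si](C)(C)C(C)(C)C)C(C)(C)C(=O)CC/C(C)=C/C=O | intermediate
17 | oxygen-bridged adduct (5,8-epoxy, 7-OTBS-6-ene, 3-one, 11-al) | O=C[C@H]2[C@]4(C)CCC(=O)C(C)(C)[C@@]4(O3)C=C(O[Si](C)(C)C(C)(C)C)[C@@]23C | intermediate
18 | 8-OTBS 5-ene-3,7-dione 11-al | O=C[C@H]1[C@]2(C)CCC(=O)C(C)(C)C2=CC(=O)[C@]1(C)O[Si](C)(C)C(C)(C)C | intermediate
19 | dimethyl (2-oxopropyl)phosphonate | COP(=O)(CC(C)=O)OC | starting material
20 | (11E)-8-OTBS-14,15-dinorlabda-5,11-diene-3,7,13-trione | CC(=O)/C=C/[C@H]1[C@]2(C)CCC(=O)C(C)(C)C2=CC(=O)[C@]1(C)O[Si](C)(C)C(C)(C)C | intermediate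
21 | 8-OTBS-14,15-dinorlabdane-3,7,13-trione | CC(=O)CC[C@H]1[C@]2(C)CCC(=O)C(C)(C)[C@H]2CC(=O)[C@]1(C)O[Si](C)(C)C(C)(C)C | intermediate
22 | ethyl (13E)-8-OTBS-3,7-dioxolabd-13-en-15-oate | CCOC(=O)/C=C(\C)CC[C@H]1[C@]2(C)CCC(=O)C(C)(C)[C@H]2CC(=O)[C@]1(C)O[Si](C)(C)C(C)(C)C | intermediate
23 | ethyl (13E)-8-hydroxy-3,7-dioxolabd-13-en-15-oate | CCOC(=O)/C=C(\C)CC[C@H]1[C@]2(C)CCC(=O)C(C)(C)[C@H]2CC(=O)[C@]1(C)O | intermediate
24 | ethyl (13E)-7,8-dihydroxy-3-oxolabd-13-en-15-oate | CCOC(=O)/C=C(\C)CC[C@H]1[C@]2(C)CCC(=O)C(C)(C)[C@H]2C[C@@H](O)[C@]1(C)O | intermediate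
25 | ethyl (13E)-8-hydroxy-3-oxo-7-(phenoxythiocarbonyloxy)labd-13-en-15-oate | CCOC(=O)/C=C(\C)CC[C@H]1[C@]2(C)CCC(=O)C(C)(C)[C@H]2C[C@@H](OC(=S)Oc3ccccc3)[C@]1(C)O | intermediate
26 | ethyl (13E)-8-hydroxy-3-oxolabd-13-en-15-oate | CCOC(=O)/C=C(\C)CC[C@H]1[C@]2(C)CCC(=O)C(C)(C)[C@H]2CC[C@]1(C)O | intermediate
27 | ethyl (13E)-3,8-bis(trimethylsilyloxy)labda-2,13-dien-15-oate | CCOC(=O)/C=C(\C)CC[C@H]1[C@]2(C)CC=C(O[Si](C)(C)C)C(C)(C)[C@H]2CC[C@]1(C)O[Si](C)(C)C | intermediate
28 | (13E)-8,15-dihydroxylabd-13-en-3-one | OC/C=C(\C)CC[C@H]1[C@]2(C)CCC(=O)C(C)(C)[C@H]2CC[C@]1(C)O | intermediate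
29 | (13E)-8,15-dihydroxy-2-(hydroxymethylene)labd-13-en-3-one | OC/C=C(\C)CC[C@H]1[C@]2(C)C/C(=C/O)C(=O)C(C)(C)[C@H]2CC[C@]1(C)O | intermediate
30 | (13E)-8,15-dihydroxy-2,3-secolabd-13-ene-2,3-dioic acid | OC/C=C(\C)CC[C@H]1[C@](C)(CC(=O)O)[C@@H](C(C)(C)C(=O)O)CC[C@]1(C)O | intermediate
31 | diallyl (13E)-8,15-dihydroxy-2,3-secolabd-13-ene-2,3-dioate | OC/C=C(\C)CC[C@H]1[C@](C)(CC(=O)OCC=C)[C@@H](C(C)(C)C(=O)OCC=C)CC[C@]1(C)O | intermediate
32 | diallyl (13R,14R)-13,14-epoxy-8,15-dihydroxy-2,3-secolabdane-2,3-dioate | OC[C@H]1O[C@]1(C)CC[C@H]2[C@](C)(CC(=O)OCC=C)[C@@H](C(C)(C)C(=O)OCC=C)CC[C@]2(C)O | intermediate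
33 | diallyl (13S,14R)-8,13-epoxy-14,15-dihydroxy-2,3-secolabdane-2,3-dioate | OC[C@@H](O)[C@]1(C)CC[C@H]2[C@](C)(CC(=O)OCC=C)[C@@H](C(C)(C)C(=O)OCC=C)CC[C@]2(C)O1 | intermediate
34 | 14,15-cyclic thionocarbonate of 33 | S=C1OC[C@@H](O1)[C@]2(C)CC[C@H]3[C@](C)(CC(=O)OCC=C)[C@@H](C(C)(C)C(=O)OCC=C)CC[C@]3(C)O2 | intermediate
35 | diallyl (13S)-8,13-epoxy-2,3-secolabd-14-ene-2,3-dioate | C=C[C@]1(C)CC[C@H]2[C@](C)(CC(=O)OCC=C)[C@@H](C(C)(C)C(=O)OCC=C)CC[C@]2(C)O1 | intermediate
36 | (13S)-8,13-epoxy-2,3-secolabd-14-ene-2,3-dioic acid | C=C[C@]1(C)CC[C@H]2[C@](C)(CC(=O)O)[C@@H](C(C)(C)C(=O)O)CC[C@]2(C)O1 | intermediate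
37 | (13S)-8,13-epoxy-2,3-secolabd-14-ene-2,3-dioic acid 2-allyl ester | C=C[C@]1(C)CC[C@H]2[C@](C)(CC(=O)OCC=C)[C@@H](C(C)(C)C(=O)O)CC[C@]2(C)O1 | intermediate
38 | diallyl (13S,14S)-13,14-epoxy-8,15-dihydroxy-2,3-secolabdane-2,3-dioate | OC[C@@H]1O[C@@]1(C)CC[C@H]2[C@](C)(CC(=O)OCC=C)[C@@H](C(C)(C)C(=O)OCC=C)CC[C@]2(C)O | intermediate
39 | diallyl (13R,14S)-8,13-epoxy-14,15-dihydroxy-2,3-secolabdane-2,3-dioate | OC[C@H](O)[C@@]1(C)CC[C@H]2[C@](C)(CC(=O)OCC=C)[C@@H](C(C)(C)C(=O)OCC=C)CC[C@]2(C)O1 | intermediate
40 | 15-O-triethylsilyl ether of 39 | CC[Si](CC)(CC)OC[C@H](O)[C@@]1(C)CC[C@H]2[C@](C)(CC(=O)OCC=C)[C@@H](C(C)(C)C(=O)OCC=C)CC[C@]2(C)O1 | intermediate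
41 | 15-O-triethylsilyl 14-O-methanesulfonyl derivative of 39 | CC[Si](CC)(CC)OC[C@H](OS(C)(=O)=O)[C@@]1(C)CC[C@H]2[C@](C)(CC(=O)OCC=C)[C@@H](C(C)(C)C(=O)OCC=C)CC[C@]2(C)O1 | intermediate
42 | 14-O-methanesulfonyl derivative of 39 (free 15-OH) | OC[C@H](OS(C)(=O)=O)[C@@]1(C)CC[C@H]2[C@](C)(CC(=O)OCC=C)[C@@H](C(C)(C)C(=O)OCC=C)CC[C@]2(C)O1 | intermediate
43 | diallyl (13R,14R)-8,13:14,15-diepoxy-2,3-secolabdane-2,3-dioate | C1O[C@H]1[C@@]2(C)CC[C@H]3[C@](C)(CC(=O)OCC=C)[C@@H](C(C)(C)C(=O)OCC=C)CC[C@]3(C)O2 | intermediate
44 | tris(allyl) ester of the target | C=C[C@]1(C)CC[C@H]2[C@](C)(CC(=O)OCC=C)[C@@H](C(C)(C)C(=O)OC[C@@H](O)[C@@]3(C)CC[C@H]4[C@](C)(CC(=O)OCC=C)[C@@H](C(C)(C)C(=O)OCC=C)CC[C@]4(C)O3)CC[C@]2(C)O1 | intermediate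
45 | CNP0107285.2 | C=C[C@]1(C)CC[C@H]2[C@](C)(CC(=O)O)[C@@H](C(C)(C)C(=O)OC[C@@H](O)[C@@]3(C)CC[C@H]4[C@](C)(CC(=O)O)[C@@H](C(C)(C)C(=O)O)CC[C@]4(C)O3)CC[C@]2(C)O1 | target

## Step count and least certain steps

Total: 32 steps. Longest linear sequence: 28 steps (steps 1–20, 21–26, 31, 32). The diol-half branch (steps 27–30) runs in parallel from 31.

**Step 9 (key step).** Several things may go wrong. Turnover may be low because a β,β-disubstituted enal is a weak dienophile, the C3 ketone competes for the Lewis acid, and the new C5–C10 bond joins two fully substituted carbons next to the quaternary C4. The face selection by a catalyst never tested on this substrate class may be poor. The adduct may revert, and the acidic catalyst may protodesilylate the furan. The fallback replaces catalyst control by a stereocentre in the tether and an achiral aluminium Lewis acid, both known chemistry. It sets out from 14. Corey–Bakshi–Shibata reduction ((S)-Me-CBS, BH3·SMe2) of the C3 ketone, whose large tertiary and small primary substituents are well differentiated, should give ethyl (2E,6R)-7-[4-(tert-butyldimethylsilyloxy)-5-methylfuran-2-yl]-6-hydroxy-3,7-dimethyloct-2-enoate F1. i-Bu2AlH reduces the ester to the (6R)-diol F2, and MnO2 oxidises only the allylic alcohol to the (6R)-hydroxy enal F3. Me2AlCl (2.2 equiv, the first equivalent forming the aluminium alkoxide) promotes the intramolecular furan Diels–Alder reaction through the chair-like tether in which the C3 oxygen is equatorial, which should give the 3-hydroxy adduct F4. Ley–Griffith oxidation of the C3 carbinol comes back to the route at 17.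

**Step 10.** The silyl triflate may instead activate the aldehyde towards capture by the enol ether. Adventitious acid may hydrolyse the enol ether to the bridged ketone without opening. The C5 cation may undergo a skeletal shift. The fallback changes the order and the mechanism to a fluoride-triggered E1cB after the aldehyde has been consumed. It sets out from 17. Olefination with 19 (LiCl, i-Pr2NEt) gives the bridged silyl enol ether enone F5. TBAF removes the silyl group and the C7 enolate expels the C5–O bond, giving (11E)-8-hydroxy-14,15-dinorlabda-5,11-diene-3,7,13-trione F6. Silylation of the tertiary alcohol (TBSOTf, 2,6-lutidine) comes back at 20.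

**Step 12.** Reduction of the hindered C5=C6 bond may stall or deliver hydrogen to the wrong face. The fallback uses hydroxyl-directed homogeneous hydrogenation. It sets out from 20. Aqueous HF frees the C8 hydroxyl to give the hydroxy dienone F6 (the compound described under step 10). [Ir(cod)(PCy3)(py)]PF6 under H2 in CH2Cl2, directed by the C8 hydroxyl that lies on the required face, should give 8-hydroxy-14,15-dinorlabdane-3,7,13-trione F7. Olefination with 8 as in step 13 comes back at 23.

**Step 18.** Silylation may be incomplete or may also convert the enoate into a silyl ketene acetal, which leads to partial ketone reduction or deconjugation of the ester. The fallback accepts reduction of both groups and restores the ketone. It sets out from 26. i-Bu2AlH gives (13E)-labd-13-ene-3,8,15-triol F8. TBSCl and imidazole protect the primary allylic alcohol as the 15-O-TBS ether F9. Dess–Martin periodinane oxidises the C3 carbinol to the 15-O-TBS ether of 28, F10. TBAF comes back at 28.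

**Step 28 (and, less so, step 22).** Ionisation at C13 would erode the inversion and open elimination or semipinacol pathways. Opening at C14 (7-endo) and ester exchange by the titanium alkoxide are further risks. The closure that places C14 axial is the harder of the two. The fallback replaces the epoxide relay by electrophile-induced etherification. It sets out from 31. N-Iodosuccinimide in CH2Cl2 induces 6-exo iodoetherification (O8 to C13, iodide anti at C14) and, after separation of the C13 epimers, should give diallyl (13R,14S)-8,13-epoxy-15-hydroxy-14-iodo-2,3-secolabdane-2,3-dioate F11. K2CO3 closes the 14,15-epoxide with inversion at C14 and comes back at 43. C13 is then under substrate control only, which is why this is held in reserve.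

## Further compounds

F1 | step 9 | ethyl (2E,6R)-7-[4-(tert-butyldimethylsilyloxy)-5-methylfuran-2-yl]-6-hydroxy-3,7-dimethyloct-2-enoate | Cc1oc(cc1O[Si](C)(C)C(C)(C)C)C(C)(C)[C@H](O)CC/C(C)=C/C(=O)OCC
F2 | step 9 | (2E,6R)-7-[4-(tert-butyldimethylsilyloxy)-5-methylfuran-2-yl]-3,7-dimethyloct-2-ene-1,6-diol | Cc1oc(cc1O[Si](C)(C)C(C)(C)C)C(C)(C)[C@H](O)CC/C(C)=C/CO
F3 | step 9 | (2E,6R)-7-[4-(tert-butyldimethylsilyloxy)-5-methylfuran-2-yl]-6-hydroxy-3,7-dimethyloct-2-enal | Cc1oc(cc1O[Si](C)(C)C(C)(C)C)C(C)(C)[C@H](O)CC/C(C)=C/C=O
F4 | step 9 | 3-hydroxy analogue of adduct 17 (3-OH equatorial) | O=C[C@H]2[C@]4(C)CC[C@@H](O)C(C)(C)[C@@]4(O3)C=C(O[Si](C)(C)C(C)(C)C)[C@@]23C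
F5 | step 10 | bridged silyl enol ether with (11E)-13-oxo side chain | CC(=O)/C=C/[C@H]2[C@]4(C)CCC(=O)C(C)(C)[C@@]4(O3)C=C(O[Si](C)(C)C(C)(C)C)[C@@]23C
F6 | step 10 | (11E)-8-hydroxy-14,15-dinorlabda-5,11-diene-3,7,13-trione | CC(=O)/C=C/[C@H]1[C@]2(C)CCC(=O)C(C)(C)C2=CC(=O)[C@]1(C)O
F7 | step 12 | 8-hydroxy-14,15-dinorlabdane-3,7,13-trione | CC(=O)CC[C@H]1[C@]2(C)CCC(=O)C(C)(C)[C@H]2CC(=O)[C@]1(C)O
F8 | step 18 | (13E)-labd-13-ene-3,8,15-triol (3-OH equatorial expected) | OC/C=C(\C)CC[C@H]1[C@]2(C)CC[C@@H](O)C(C)(C)[C@H]2CC[C@]1(C)O
F9 | step 18 | 15-O-TBS ether of F8 | CC(C)(C)[Si](C)(C)OC/C=C(\C)CC[C@H]1[C@]2(C)CC[C@@H](O)C(C)(C)[C@H]2CC[C@]1(C)O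
F10 | step 18 | 15-O-TBS ether of 28 | CC(C)(C)[Si](C)(C)OC/C=C(\C)CC[C@H]1[C@]2(C)CCC(=O)C(C)(C)[C@H]2CC[C@]1(C)O
F11 | step 28 | diallyl (13R,14S)-8,13-epoxy-15-hydroxy-14-iodo-2,3-secolabdane-2,3-dioate | OC[C@H](I)[C@@]1(C)CC[C@H]2[C@](C)(CC(=O)OCC=C)[C@@H](C(C)(C)C(=O)OCC=C)CC[C@]2(C)O1
A1 | alternative 1 | bis(2-trimethylsilylethyl) (13R,14R)-8,13-epoxy-14,15-dihydroxy-2,3-secolabdane-2,3-dioate | OC[C@@H](O)[C@@]3(C)CC[C@H]4[C@](C)(CC(=O)OCC[Si](C)(C)C)[C@@H](C(C)(C)C(=O)OCC[Si](C)(C)C)CC[C@]4(C)O3
A2 | alternative 1 | bis(2-trimethylsilylethyl) (13S,14R)-13,14-epoxy-8,15-dihydroxy-2,3-secolabdane-2,3-dioate | OC[C@H]1O[C@@]1(C)CC[C@H]2[C@](C)(CC(=O)OCC[Si](C)(C)C)[C@@H](C(C)(C)C(=O)OCC[Si](C)(C)C)CC[C@]2(C)O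
A3 | alternative 2 | 3-hydroxy-ent-manoyl oxide (equatorial 3-OH) | C=C[C@]1(C)CC[C@H]2[C@](C)(CC[C@@H](O)C4(C)C)[C@@H]4CC[C@]2(C)O1
A4 | alternative 2 | (3R,13S)-epoxygeranyllinalool | C=C[C@](O)(C)CC/C=C(\C)CC/C=C(\C)CC[C@H]1OC1(C)C
A5 | alternative 3 | ring B diketone with C10 allyl and C9 3-oxobutyl groups | CC(=O)CC[C@H]2[C@](C)(CC=C)[C@@H](C(C)(C)C(=O)OC)CCC2=O
A6 | alternative 3 | methyl 2-methyl-2-(2-methyl-4-oxocyclohex-2-en-1-yl)propanoate | CC1=CC(=O)CC[C@@H]1C(C)(C)C(=O)OC
A7 | alternative 3 | allyltrimethylsilane | C=CC[Si](C)(C)C
A8 | alternative 3 | methyl vinyl ketone | C=CC(C)=O
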